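**Retrosynthetic overview**
- The two acetates, the isobutyrate and the exocyclic methylene are added last to a bicyclic core: the cis‑fused γ‑lactone on a cyclohexane‑1,4‑diol.
- The cyclohexane is closed last by one double allylboration. An enantioenriched allylic 1,2‑bis(boronate) (the C5/C10 unit, with both alkenyl groups latent in it) adds first to C6 of a lactone aldehyde (C5–C6). The transposed allylboronate then adds to C9 (C9–C10).
- Enabling feature: ring carbons C6 and C9 are 1,4‑related secondary carbinols, each bonded to one of the two adjacent ring carbons (C5, C10) that carry the 2‑substituted allyl and the vinyl group. The ring therefore holds two overlapping homoallylic‑alcohol units, O–C9–C10–C1=C2 and O–C6–C5–C10(=C1 before transposition).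
- Ring order: γ‑lactone first (D‑proline aldol sets C7 and C8), cyclohexane second (C5, C6, C9, C10 relayed from the C–B stereocentre and the ring).
- The bis(boronate) comes from a dienyne by Cu‑catalysed double protoboration; the dienyne comes from propargyl alcohol by carboalumination/cross‑coupling.

Key step: step 7

Remark: elemane numbering is used for all compounds (C10 = quaternary ring carbon with the C14 methyl and the C1=C2 vinyl group; C9 = acetoxy carbon; C8 = lactone‑oxygen carbon; C7 bears C11(=C13)–C12; C6 = isobutyryloxy carbon; C5 bears C4(=C3)–C15). β means the face of the C10 methyl group. The C11 epimers of 17 and 18 converge in step 9 and are left unspecified. The route has not been run; every statement about outcome is an expectation.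

**Step 1**
Reactants: 1 2‑bromoprop‑2‑en‑1‑ol
Product: 2 [(2‑bromoprop‑2‑en‑1‑yl)oxy](tert‑butyl)diphenylsilane
Conditions: TBDPSCl, imidazole, CH2Cl2, 0 °C to rt
Reagents that add atoms: tert‑butyl(chloro)diphenylsilane, CC(C)(C)[Si](Cl)(c1ccccc1)c1ccccc1
Why: Imidazole‑promoted silylation of a primary alcohol gives an ether that should survive the organometallic, basic and acidic steps up to step 11; no stereocentre is involved.

**Step 2**
Reactants: 3 prop‑2‑yn‑1‑ol; 2 [(2‑bromoprop‑2‑en‑1‑yl)oxy](tert‑butyl)diphenylsilane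
Product: 5 (2E)‑4‑{[(tert‑butyldiphenylsilyl)oxy]methyl}‑2‑methylpenta‑2,4‑dien‑1‑ol, via alkenylalane 4 (not isolated)
Conditions: AlMe3 (3 equiv), Cp2ZrCl2 (0.25 equiv), CH2Cl2, 0 °C to rt; then 2, Pd(PPh3)4 (5 mol%), ZnCl2, THF, rt
Reagents that add atoms: trimethylaluminium, C[Al](C)C
Why: Negishi Zr‑catalysed carboalumination adds Me–Al syn across the alkyne (methyl to the internal carbon), and Pd/Zn cross‑coupling of the alkenylalane with the vinyl bromide proceeds with retention, so the trisubstituted alkene should form as the E isomer (side chain cis to methyl).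

**Step 3**
Reactants: 5 (2E)‑dienol
Product: 6 (2E)‑4‑{[(tert‑butyldiphenylsilyl)oxy]methyl}‑2‑methylpenta‑2,4‑dienal
Conditions: MnO2, CH2Cl2, rt
Reagents that add atoms: none
Why: Activated MnO2 oxidises the allylic primary alcohol selectively to the enal without alkene isomerisation.

**Step 4**
Reactants: 6 (2E)‑dienal
Product: 7 tert‑butyl{[(3E)‑4‑methyl‑2‑methylidenehex‑3‑en‑5‑yn‑1‑yl]oxy}diphenylsilane
Conditions: TMSCHN2, LDA, THF, –78 °C to rt
Reagents that add atoms: (trimethylsilyl)diazomethane, C[Si](C)(C)C=[N+]=[N-]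
Why: Colvin homologation (1,2‑addition of lithiated TMS‑diazomethane, Peterson elimination to the alkylidene carbene, 1,2‑H shift) converts the enal into the terminal enyne and leaves the alkene geometry untouched.

**Step 5**
Reactants: 7 (3E)‑dienyne
Product: 9 tert‑butyl{[(3E,5S)‑4‑methyl‑2‑methylidene‑5,6‑bis(4,4,5,5‑tetramethyl‑1,3,2‑dioxaborolan‑2‑yl)hex‑3‑en‑1‑yl]oxy}diphenylsilane, via trienylboronate 8 (not isolated)
Conditions: B2pin2 (2.1 equiv), MeOH (3 equiv), CuCl (7.5 mol%), chiral sulfonate‑bridged imidazolinium salt (7.5 mol%), NaOtBu (30 mol%), THF, –15 °C to rt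
Reagents that add atoms: bis(pinacolato)diboron, CC1(C)OB(OC1(C)C)B1OC(C)(C)C(C)(C)O1
Why: NHC–Cu‑catalysed tandem double protoboration of a terminal alkyne: the first Cu–B syn addition/protonation gives the (E)‑alkenylboronate 8, and the second Cu–B addition places copper α to boron and creates the allylic C–B stereocentre, whose (S) configuration is set by the ligand enantiomer chosen.

**Step 6**
Reactants: 10 methyl 4‑oxobutanoate; 11 2,2‑dimethoxyacetaldehyde
Product: 13 (2S,3R)‑2‑(dimethoxymethyl)‑5‑oxooxolane‑3‑carbaldehyde (cis), via aldol adduct 12 (not isolated)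
Conditions: D‑proline (20 mol%), DMF, 4 °C, slow addition of 10; then PPTS, CH2Cl2, rt
Reagents that add atoms: none
Why: Proline enamine cross‑aldol onto the non‑enolisable acetal aldehyde (Houk–List transition state) should give the anti adduct, D‑proline setting (3R,4S) = C7/C8, and lactonisation of the γ‑hydroxy ester turns the anti pair into the cis‑4,5‑disubstituted lactone with C6 as free aldehyde and C9 masked as acetal.

**Step 7**
Reactants: 9 (3E,5S)‑bis(boronate); 13 cis‑lactone aldehyde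
Product: 16 (5S,6S,7S,8S,9S,10S)‑15‑[(tert‑butyldiphenylsilyl)oxy]‑6β,9α‑dihydroxy‑11,13‑dihydroelema‑1,3‑dien‑12,8‑olide, via borate allylboronate 14 (not isolated), via hydroxy aldehyde 15 (not isolated)
Conditions: 9 (1.1 equiv), CH2Cl2, rt, 24 h; then TFA/H2O (9:1), 0 °C to rt; NaHCO3 work‑up
Reagents that add atoms: water, O
Why: Both C–C bonds form by allylboration through closed chair (Zimmerman–Traxler) transition states, the closest precedent being the tandem double allylboration of 1,4‑dicarbonyls with diene‑derived allylic 1,2‑bis(boronates). In the intermolecular event the aldehyde carbon C6 of 13 bonds to C5 of 9 with the α‑CH2Bpin group axial (avoiding A(1,2) strain with the C10 methyl) and the (E)‑placed side chain equatorial, so C5 and C6 are set by transfer of the C–B stereocentre of 9 (reagent control, which has to override the opposing Felkin preference of C7) as the 6‑OH/5‑side‑chain cis pair, and boron transposition leaves the (Z)‑allylboronate 14. Site selectivity (C6 before C9, although an α‑oxygenated aldehyde would be the more reactive one) is secured by keeping C9 as the dimethyl acetal during this event. Aqueous TFA then cleaves the borate and the acetal to 15 (resting as its five‑membered lactol with the new C6 hydroxyl), whose aldehyde is attacked by C10 in a 6‑exo‑trig closure of the cyclohexane through a cis‑fused bicyclic chair–chair transition state. Because the (Z) geometry forces the ring tether axial and the C10 methyl equatorial on the boron chair, O9 ends up cis to the new vinyl group, and only the chair that keeps the C5 side chain and the C7–C11 branch equatorial is accessible, which fixes C10 (methyl β, vinyl α) and C9 (OH α) relative to C5–C8 by substrate control. The step thus creates the carbocycle, four contiguous stereocentres, the quaternary centre and the vinyl group in one flask.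

**Step 8**
Reactants: 16 diol lactone
Product: 17 11‑[(dimethylamino)methyl] derivative of 16 (C11 epimers)
Conditions: LDA (3.3 equiv), THF, –78 °C; Me2N=CH2 I, –78 to –20 °C; AcOH quench
Reagents that add atoms: N,N‑dimethylmethyleneiminium iodide (Eschenmoser's salt), C=[N+](C)C.[I-]
Why: Polyanion Mannich reaction: both hydroxyls and the lactone α‑CH2 are deprotonated, the lactone is held as its enolate (so the cis C6 alkoxide cannot cause lactone migration) and is C‑alkylated by the iminium salt; the new C11 centre is removed in step 9.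

**Step 9**
Reactants: 17 Mannich base
Product: 19 (5S,6S,7S,8S,9S,10S)‑15‑[(tert‑butyldiphenylsilyl)oxy]‑6β,9α‑dihydroxyelema‑1,3,11(13)‑trien‑12,8‑olide, via ammonium iodide 18 (not isolated)
Conditions: MeI, MeOH, rt; then aq. NaHCO3, CH2Cl2, rt
Reagents that add atoms: none
Why: N‑quaternisation followed by mild base‑induced β‑elimination of trimethylamine (Hofmann‑type) is the standard way to an α‑methylene γ‑lactone and tolerates free hydroxyls and the alkenes.

**Step 10**
Reactants: 19 α‑methylene diol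
Product: 20 6‑O‑isobutyrate of 19 (9α‑OH free)
Conditions: (iPrCO)2O (1.2 equiv), Et3N, DMAP (0.2 equiv), CH2Cl2, 0 °C to rt
Reagents that add atoms: isobutyric anhydride, CC(C)C(=O)OC(=O)C(C)C
Why: DMAP‑catalysed acylation should take the C6 hydroxyl first, because the C9 hydroxyl is neopentylic (next to the quaternary C10) and the bulky anhydride amplifies the difference.

**Step 11**
Reactants: 20 6‑O‑isobutyrate
Product: 21 (5S,6S,7S,8S,9S,10S)‑9α,15‑dihydroxy‑6β‑(isobutyryloxy)elema‑1,3,11(13)‑trien‑12,8‑olide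
Conditions: HF·pyridine, THF/pyridine, 0 °C to rt
Reagents that add atoms: none
Why: Buffered fluoride removes the primary TBDPS ether without base, so the esters and the Michael‑acceptor lactone are left alone.

**Step 12**
Reactants: 21 9,15‑diol
Product: 22 CNP0500052.1, (5S,6S,7S,8S,9S,10S)‑9α,15‑diacetoxy‑6β‑(isobutyryloxy)elema‑1,3,11(13)‑trien‑12,8‑olide
Conditions: Ac2O, pyridine, DMAP, rt to 40 °C
Reagents that add atoms: acetic anhydride, CC(=O)OC(C)=O
Why: Exhaustive acetylation esterifies the primary allylic and the hindered secondary hydroxyl in one operation; no stereocentre is touched.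

**Compound list**
1 | 2‑bromoprop‑2‑en‑1‑ol | C=C(Br)CO | starting material
2 | [(2‑bromoprop‑2‑en‑1‑yl)oxy](tert‑butyl)diphenylsilane | C=C(Br)CO[Si](c1ccccc1)(c1ccccc1)C(C)(C)C | intermediate
3 | prop‑2‑yn‑1‑ol | C#CCO | starting material
4 | (E)‑alkenylalane, dimethyl[(1E)‑3‑(dimethylalumanyloxy)‑2‑methylprop‑1‑en‑1‑yl]alumane (not isolated) | C[Al](C)/C=C(\C)CO[Al](C)C | intermediate
5 | (2E)‑4‑{[(tert‑butyldiphenylsilyl)oxy]methyl}‑2‑methylpenta‑2,4‑dien‑1‑ol | OC/C(C)=C/C(=C)CO[Si](c1ccccc1)(c1ccccc1)C(C)(C)C | intermediate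
6 | (2E)‑4‑{[(tert‑butyldiphenylsilyl)oxy]methyl}‑2‑methylpenta‑2,4‑dienal | O=C/C(C)=C/C(=C)CO[Si](c1ccccc1)(c1ccccc1)C(C)(C)C | intermediate
7 | tert‑butyl{[(3E)‑4‑methyl‑2‑methylidenehex‑3‑en‑5‑yn‑1‑yl]oxy}diphenylsilane | C#C/C(C)=C/C(=C)CO[Si](c1ccccc1)(c1ccccc1)C(C)(C)C | intermediate
8 | (3E,5E)‑trienylboronate, 6‑Bpin derivative of the 4‑methyl‑2‑methylidenehexa‑3,5‑dienyl silyl ether (not isolated) | CC1(C)OB(/C=C/C(C)=C/C(=C)CO[Si](c2ccccc2)(c2ccccc2)C(C)(C)C)OC1(C)C | intermediate
9 | tert‑butyl{[(3E,5S)‑4‑methyl‑2‑methylidene‑5,6‑bis(4,4,5,5‑tetramethyl‑1,3,2‑dioxaborolan‑2‑yl)hex‑3‑en‑1‑yl]oxy}diphenylsilane | CC1(C)OB(C[C@H](B2OC(C)(C)C(C)(C)O2)/C(C)=C/C(=C)CO[Si](c2ccccc2)(c2ccccc2)C(C)(C)C)OC1(C)C | intermediate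
10 | methyl 4‑oxobutanoate | COC(=O)CCC=O | starting material
11 | 2,2‑dimethoxyacetaldehyde | COC(OC)C=O | starting material
12 | methyl (3R,4S)‑3‑formyl‑4‑hydroxy‑5,5‑dimethoxypentanoate, anti aldol adduct (not isolated) | COC(OC)[C@@H](O)[C@@H](CC(=O)OC)C=O | intermediate
13 | (2S,3R)‑2‑(dimethoxymethyl)‑5‑oxooxolane‑3‑carbaldehyde (cis) | COC(OC)[C@H]1OC(=O)C[C@H]1C=O | intermediate
14 | first allylboration adduct: lactone acetal with C6–O–Bpin, the C5 side chain and the (Z)‑C10=C1–C2H2–Bpin allylboronate; C5–C8 configured as in 16 (not isolated) | COC(OC)[C@H]1OC(=O)C[C@H]1[C@@H](OB2OC(C)(C)C(C)(C)O2)[C@H](/C(C)=C\CB2OC(C)(C)C(C)(C)O2)C(=C)CO[Si](c2ccccc2)(c2ccccc2)C(C)(C)C | intermediate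
15 | hydroxy aldehyde: C6–OH, C9 aldehyde, (Z)‑allylboronate; rests as the C6–O–C9 lactol (not isolated) | O=C[C@H]1OC(=O)C[C@H]1[C@@H](O)[C@H](/C(C)=C\CB2OC(C)(C)C(C)(C)O2)C(=C)CO[Si](c2ccccc2)(c2ccccc2)C(C)(C)C | intermediate
16 | (5S,6S,7S,8S,9S,10S)‑15‑[(tert‑butyldiphenylsilyl)oxy]‑6β,9α‑dihydroxy‑11,13‑dihydroelema‑1,3‑dien‑12,8‑olide (H‑5α, H‑7α, H‑8α; 10β‑methyl, 10α‑vinyl) | C=C[C@]1(C)[C@H](O)[C@H]2OC(=O)C[C@H]2[C@@H](O)[C@H]1C(=C)CO[Si](c1ccccc1)(c1ccccc1)C(C)(C)C | intermediate
17 | 11‑[(dimethylamino)methyl] derivative of 16 (C11 epimers) | C=C[C@]1(C)[C@H](O)[C@H]2OC(=O)C(CN(C)C)[C@H]2[C@@H](O)[C@H]1C(=C)CO[Si](c1ccccc1)(c1ccccc1)C(C)(C)C | intermediate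
18 | 11‑[(trimethylammonio)methyl] iodide of 16 (not isolated) | C=C[C@]1(C)[C@H](O)[C@H]2OC(=O)C(C[N+](C)(C)C)[C@H]2[C@@H](O)[C@H]1C(=C)CO[Si](c1ccccc1)(c1ccccc1)C(C)(C)C.[I-] | intermediate
19 | (5S,6S,7S,8S,9S,10S)‑15‑[(tert‑butyldiphenylsilyl)oxy]‑6β,9α‑dihydroxyelema‑1,3,11(13)‑trien‑12,8‑olide | C=C[C@]1(C)[C@H](O)[C@H]2OC(=O)C(=C)[C@H]2[C@@H](O)[C@H]1C(=C)CO[Si](c1ccccc1)(c1ccccc1)C(C)(C)C | intermediate
20 | 6‑O‑isobutyrate of 19 | C=C[C@]1(C)[C@H](O)[C@H]2OC(=O)C(=C)[C@H]2[C@@H](OC(=O)C(C)C)[C@H]1C(=C)CO[Si](c1ccccc1)(c1ccccc1)C(C)(C)C | intermediate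
21 | (5S,6S,7S,8S,9S,10S)‑9α,15‑dihydroxy‑6β‑(isobutyryloxy)elema‑1,3,11(13)‑trien‑12,8‑olide | C=C[C@]1(C)[C@H](O)[C@H]2OC(=O)C(=C)[C@H]2[C@@H](OC(=O)C(C)C)[C@H]1C(=C)CO | intermediate
22 | CNP0500052.1, (5S,6S,7S,8S,9S,10S)‑9α,15‑diacetoxy‑6β‑(isobutyryloxy)elema‑1,3,11(13)‑trien‑12,8‑olide | C=C[C@]1(C)[C@H](OC(C)=O)[C@H]2OC(=O)C(=C)[C@H]2[C@@H](OC(=O)C(C)C)[C@H]1C(=C)COC(C)=O | target

**Totals**
Total step count: 12.
Longest linear sequence: 11 steps (steps 1–5, then 7–12).

**Three steps most likely to fail**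

Step 7. What may go wrong:
- protodeboronation of the (Z)‑allylboronate, or acid‑promoted migration of the lactone from O8 to the cis O6, while the acetal is being hydrolysed;
- erosion of reagent control in the Felkin‑mismatched first addition;
- slow ring closure through the transition state that carries O6, O8 and the C10 methyl syn‑axial.

Fallback (stepwise, with O6 capped before the ring is closed): it sets out from 9 and 13, which are combined as in the first half of step 7. A neutral aqueous work‑up should give the allylboronate alcohol F1 with the allylboronate intact. Isobutyric anhydride/DMAP gives its isobutyrate F2. TFA/H2O then releases the C9 aldehyde, which closes the ring by the same intramolecular allylboration to the 6‑O‑isobutyryl‑9‑hydroxy lactone F3. LDA (2.2 equiv) and Eschenmoser's salt give the Mannich base F4, MeI gives the ammonium iodide F5, and NaHCO3 gives 20, where the route is rejoined for steps 11 and 12. This variant also makes step 10 unnecessary.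

Step 5. What may go wrong: boryl‑copper addition across the conjugated trienylboronate in a 1,4‑ or 1,6‑sense or to the 1,1‑disubstituted alkene, or low enantiofacial control in the second addition.

Fallback: it sets out from 6. Wittig methylenation (Ph3P=CH2, THF, 0 °C) gives the (E)‑triene F6. Pt‑catalysed enantioselective diboration of its terminal vinyl group (Pt2(dba)3, TADDOL‑derived phosphonite, B2pin2, THF, 60 °C) returns to 9. The 1,2‑ versus 1,4‑mode of addition would have to be checked, since trans‑dienes tend to add 1,4 with this catalyst type.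

Step 10. What may go wrong: poor or inverted site selectivity between the two hindered secondary hydroxyls, or double acylation.

Fallback (inverted order of acylation): it sets out from 19. Ac2O (1.0 equiv), DMAP, –20 °C gives the 9‑O‑acetate F7 (mono‑esters separable). Isobutyryl chloride, DMAP, pyridine, 40 °C gives the 9‑O‑acetyl‑6‑O‑isobutyryl silyl ether F8. HF·pyridine gives the primary alcohol F9, and Ac2O/pyridine gives 22.

Further compounds
F1 | step 7 | allylboronate alcohol (C6–OH free; acetal, lactone and (Z)‑allyl‑Bpin as in 14) | COC(OC)[C@H]1OC(=O)C[C@H]1[C@@H](O)[C@H](/C(C)=C\CB2OC(C)(C)C(C)(C)O2)C(=C)CO[Si](c2ccccc2)(c2ccccc2)C(C)(C)C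
F2 | step 7 | 6‑O‑isobutyrate of F1 | COC(OC)[C@H]1OC(=O)C[C@H]1[C@@H](OC(=O)C(C)C)[C@H](/C(C)=C\CB2OC(C)(C)C(C)(C)O2)C(=C)CO[Si](c2ccccc2)(c2ccccc2)C(C)(C)C
F3 | step 7 | 6‑O‑isobutyryl‑9α‑hydroxy‑11,13‑dihydro lactone (15‑OTBDPS) | C=C[C@]1(C)[C@H](O)[C@H]2OC(=O)C[C@H]2[C@@H](OC(=O)C(C)C)[C@H]1C(=C)CO[Si](c1ccccc1)(c1ccccc1)C(C)(C)C
F4 | step 7 | 11‑[(dimethylamino)methyl] derivative of F3 | C=C[C@]1(C)[C@H](O)[C@H]2OC(=O)C(CN(C)C)[C@H]2[C@@H](OC(=O)C(C)C)[C@H]1C(=C)CO[Si](c1ccccc1)(c1ccccc1)C(C)(C)C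
F5 | step 7 | 11‑[(trimethylammonio)methyl] iodide of F3 | C=C[C@]1(C)[C@H](O)[C@H]2OC(=O)C(C[N+](C)(C)C)[C@H]2[C@@H](OC(=O)C(C)C)[C@H]1C(=C)CO[Si](c1ccccc1)(c1ccccc1)C(C)(C)C.[I-]
F6 | step 5 | tert‑butyl{[(3E)‑4‑methyl‑2‑methylidenehexa‑3,5‑dien‑1‑yl]oxy}diphenylsilane | C=C/C(C)=C/C(=C)CO[Si](c1ccccc1)(c1ccccc1)C(C)(C)C
F7 | step 10 | 9‑O‑acetate of 19 (6β‑OH free) | C=C[C@]1(C)[C@H](OC(C)=O)[C@H]2OC(=O)C(=C)[C@H]2[C@@H](O)[C@H]1C(=C)CO[Si](c1ccccc1)(c1ccccc1)C(C)(C)C
F8 | step 10 | 9‑O‑acetyl‑6‑O‑isobutyryl‑15‑O‑TBDPS triene lactone | C=C[C@]1(C)[C@H](OC(C)=O)[C@H]2OC(=O)C(=C)[C@H]2[C@@H](OC(=O)C(C)C)[C@H]1C(=C)CO[Si](c1ccccc1)(c1ccccc1)C(C)(C)C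
F9 | step 10 | 9‑O‑acetyl‑6‑O‑isobutyryl‑15‑hydroxy triene lactone | C=C[C@]1(C)[C@H](OC(C)=O)[C@H]2OC(=O)C(=C)[C@H]2[C@@H](OC(=O)C(C)C)[C@H]1C(=C)CO
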